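# Proposed synthesis of CNP0176600.1 (compound 32) by anti-carbomagnesiation three-component union across C1=C10

## Analysis of the target

Compound 32 is a cis,cis-germacranolide: a ten-membered carbocycle (C1–C10) with two trisubstituted Z ring alkenes, C1=C10 and C4=C5, fused trans across C7–C8 to an α-methylene-γ-butyrolactone (C11–C13, lactone oxygen on C8). The ring carries five stereocentres, C2 (S), C6 (R), C7 (S), C8 (R) and C9 (R), and a sixth, (R), sits in the 2-methylbutanoate on O6. C6 to C9 form one contiguous array in which, in an extended C5–C10 zigzag, the oxygens on C6, C8 and C9 and the C11 branch on C7 lie on the same side; this means a trans relationship of H7 and H8 and a syn C8/C9 diol, whereas C2 is related to C9 only 1,4 across the C1=C10 alkene. The sensitive groups are the exocyclic methylene lactone (conjugate addition, translactonisation), the two secondary allylic alcohols (a Z γ-hydroxy enone formed by oxidising one while the other is free would close to a furan), the C6 ester and the doubly allylic C3 methylene. The difficulty lies in a strained medium ring whose two Z alkenes cannot be left to thermodynamic control, in four adjacent stereocentres at the site of ring closure and in one remote stereocentre. The plan rests on the observation that O9, the C10 methyl group and O2 sit on the Z C1=C10 alkene as a 2-methyl-(Z)-but-2-ene-1,4-diol, which is what remains when a methyl–metal bond adds anti across the alkyne of a C9 propargylic alkoxide and the resulting C1–metal bond is intercepted by a C2 aldehyde. A second feature, the C13–C11–C7 allyl unit of the lactone next to the C6 carbinol, dictates how the ring is closed.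

## Retrosynthetic reasoning

**32 ⇒ 31 ⇒ 29 + 30.** The two free allylic alcohols are released last from the bis-silyl ether 31. The O6 ester is attached just before, from the ring alcohol 29 and the acid 30. At that point O6 is the only free hydroxyl, so no regiochemical question arises and the acid stereocentre is never exposed to strong base.

**29 ⇒ 27 (C6–C7).** This is the only ring bond that joins the γ-carbon of a lactone-derived allyl unit (C13–C11=C7) to a carbinol carbon. Cutting it opens the ten-membered ring, removes the C6 and C7 stereocentres and returns the exocyclic methylene as an allylic bromide in the butenolide 27. The forward reaction must make the allylchromium 28 add to the C6 enal through C7, on the butenolide face opposite C9, through a chair transition state.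

**27 ⇒ 26 ⇒ 25 ⇒ 24 ⇒ 21 + 22.** The enal comes from the primary silyl ether of 25 by way of the allylic alcohol 26. The butenolide C7=C11 bond is cut by retro ring-closing metathesis to the acrylate 24, and the ester is cut to the C8 alcohol 21 and the acid 22, used as its chloride 23. The C7 vinyl group therefore serves as a latent ring carbon, and no stereocentre is touched in making the lactone.

**21 ⇒ 20 ⇒ 19.** O8 must be an ether that survives organomagnesium chemistry and can be freed alone, hence PMB. O2 and O9 are held as silyl ethers to the end.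

**19 ⇒ 18 ⇒ 17 ⇒ 16 ⇒ 15 ⇒ 14.** The three-component union cannot be trusted to set C2, so 14 is planned as the pair of C2 epimers. C2 is disconnected as a C–H bond to the enone 18, from which reagent control gives the single alcohol 19. Both epimers converge on 18. O9 has to be silylated before the oxidation, otherwise the Z γ-hydroxy enone would cyclise and aromatise. The more accessible O2 is therefore masked as an acetate (15), O9 is silylated (16) and O2 is released again (17).

**14 ⇒ 7 + 12 + 11 (key disconnection).** The C10–CH3 and C1–C2 bonds are cut. All ten ring carbons then fall into two fragments of similar size plus 12. The Z geometry of C1=C10 follows from the mechanism through the chelate 13, and no ring has to be formed. The forward step needs anti addition with methyl on C10 and trapping of the C1–metal bond by 11 faster than its enolisation.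

**7 ⇒ 5 + 6; 5 ⇒ 4 ⇒ 3 ⇒ 2 ⇒ 1.** The C9–C10 bond is cut to the α-alkoxy aldehyde 5 and the acetylide 6, so that C9 is set from C8 by chelation. C8 itself comes from resolution of the racemic epoxide 1 to the diol 2. The PMB group is placed on the secondary oxygen through the acetal 3 and its reductive opening to 4.

**11 ⇒ 9 ⇒ 8.** The C2 aldehyde is traced through the alkenylborane 10 to the terminal alkyne of 9 (anti-Markovnikov hydration). The Z C4=C5 alkene and the differentiated termini (alcohol and alkyne) are bought with 8, so no selective protection between two similar hydroxyls is needed.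

## Alternatives that were turned down

Alternative 1: [2,3]-Wittig ring contraction.
- Disconnection: the C6–C7 bond is again the strategic bond, but it is cut sigmatropically. The ten-membered carbinol A1 (free C6 hydroxyl, C11 carrying an acrolein acetal as the future C12, O2, O8 and O9 silylated) is traced back to the thirteen-membered bis-allylic ether A2, in which an oxygen bridges C6 and C13.
- Forward key step: LiN(iPr)2 A3 would remove a proton from C6 of A2. The carbanion attacks C7 through a five-membered transition state while the O–C13 bond breaks. The C6–C7 bond, the C6 carbinol, the C7 centre and the C11=C13 methylene of A1 appear together and the ring shrinks by three atoms.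
- For: the carbocycle arises by contraction of a larger, less strained ring, so no high-dilution C–C macrocyclisation is needed. C6 and C7 are set in one concerted suprafacial shift. On that single event it is mechanistically tidier than the chromium closure chosen here.
- Against: A2 has two α-oxygenated allylic methylenes (C6 and C13) of similar acidity, so the site of lithiation is not secured, and a [1,2]-shift competes. The sense of induction depends on the conformation of a thirteen-membered ring with two Z alkenes and three silyloxy groups. After the shift, A1 still needs acetal hydrolysis, C12 oxidation, release of O8 alone from three identical silyl ethers, lactonisation and O6 acylation.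
- Comparison: A2 already contains C2, C8, C9 and the Z C1=C10 alkene, so the problem that the chosen key step solves in one flask is only moved earlier and a macro-etherification is added. The chosen route accepts a harder ring closure in exchange for a short, convergent build-up of the whole carbon chain.

Alternative 2: Nozaki–Hiyama–Kishi closure at C9–C10.
- Disconnection: the C9–C10 bond of A4, the C2 silyl ether of 32, is cut to the seco compound A5, a C9 aldehyde carrying a (Z)-C10 alkenyl iodide.
- Forward key step: CrCl2 A6 with catalytic NiCl2 A7 would turn the iodide of A5 into an alkenylchromium species that adds to the aldehyde, forming the ring and the C9 carbinol.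
- For: the Z geometry is stored in the iodide. The conditions tolerate the ester and the methylene lactone. A4 is one desilylation from 32, so the endgame is shorter and more convergent than the chosen one; on lateness of ring closure this alternative is stronger.
- Against: C9 is created in the macrocyclisation. Alkenylchromium additions to α-oxygenated aldehydes normally follow the Felkin sense (anti), whereas 32 needs the syn C8/C9 diol, so only ring constraints could deliver it. The aldehyde of A5 sits on C8, α to the lactone oxygen, and is prone to epimerisation. The iodide is on a hindered, fully substituted alkenyl carbon. A5 must carry the methylene lactone and the ester through its whole preparation, which would itself need a carbometallation for the iodide.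
- Comparison: the chosen route sets C9 early in an acyclic, chelation-controlled step and uses chromium only where its intrinsic preferences (anti, trans) match the target.

Alternative 3: Wharton–Grob fragmentation.
- Disconnection: the C9 ketone and the Z C4=C5 alkene of the cyclodecadienone A8 are reconnected through a C4–C9 bond to the cis-decalin A9, a tertiary C9 alcohol with an equatorial C5 mesylate.
- Forward key step: KOtBu A10 would form the C9 alkoxide of A9. The C4–C9 bond anti-periplanar to the C5–O bond cleaves, releasing the ten-membered ring.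
- For: the alkene geometry is stereospecific, read from the relative configuration at C4 and C5, and the medium ring appears without any macrocyclisation. On both points it is clearly stronger than the chosen route.
- Against: A9 has seven stereocentres, including a quaternary C4 and a tertiary carbinol, and its construction would dominate the step count. The C9 ketone of A8 must then be reduced to the syn C8/C9 diol against the chelation-controlled sense. C12 must be oxidised and lactonised late. Three classes of protecting groups have to be orchestrated, and the basic fragmentation conditions expose the α-alkoxy ketone to epimerisation at C8.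
- Comparison: the chosen route reaches all ring carbons in acyclic form within eight steps with C8 and C9 already correct. It gives up the fragmentation's geometric certainty at C4=C5 by buying that alkene, and gives up the ring-strain advantage by accepting a chromium-mediated closure.

Key step: step 8

Assumption: the (S,S) antipode of (salen)Co(OAc) is taken to be the one that hydrolyses (R)-butadiene monoxide (otherwise its mirror image is used), and 8 and 30 are taken as purchasable in the stated configurations.

Numbering remark: C1–C13 in the text follow the germacranolide numbering of 32, while locants inside systematic names follow chain numbering (undecatriene C3 = C8, C4 = C9, C7 = C2, C11 = C6); compounds 14–17 are each the pair of C2 epimers (C7 of the chain), numbered as one compound and drawn without a configuration at that carbon; TBS = tert-butyldimethylsilyl, PMB = 4-methoxybenzyl.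

## Route

Step 1
Reactants: 1 racemic butadiene monoxide (2-vinyloxirane)
Product: 2 (2R)-but-3-ene-1,2-diol
Conditions: (S,S)-(salen)Co(OAc) (trivalent cobalt; salen = N,N'-bis(3,5-di-tert-butylsalicylidene)-1,2-cyclohexanediamine dianion; 0.5 mol%), H2O (0.45 equiv), minimal THF, 0 °C → rt; unreacted epoxide distilled off
Reagents that add atoms: water, O
Why: Hydrolytic kinetic resolution: the chiral cobalt complex delivers water to the terminal carbon of one epoxide enantiomer only, so the secondary C–O bond is untouched and the (R)-epoxide gives the (R)-diol; with water limiting, the diol should be of high enantiomeric purity, which sets the future C8.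

Step 2
Reactants: 2 (2R)-but-3-ene-1,2-diol
Product: 3 (4R)-4-ethenyl-2-(4-methoxyphenyl)-1,3-dioxolane (both configurations at the acetal carbon)
Conditions: 4-MeOC6H4CH(OMe)2, PPTS (cat.), CH2Cl2, rt
Reagents that add atoms: 4-methoxybenzaldehyde dimethyl acetal, COC(OC)c1ccc(OC)cc1
Why: Acid-catalysed transacetalisation of a 1,2-diol; the acetal epimers do not matter because that carbon is reduced in the next step.

Step 3
Reactants: 3 (4R)-4-ethenyl-2-(4-methoxyphenyl)-1,3-dioxolane
Product: 4 (2R)-2-[(4-methoxybenzyl)oxy]but-3-en-1-ol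
Conditions: i-Bu2AlH, CH2Cl2, −78 → 0 °C; aq. potassium sodium tartrate
Reagents that add atoms: none
Why: Regioselective reductive opening of a 4-methoxybenzylidene acetal: aluminium binds the less hindered primary oxygen, that C–O bond breaks and hydride reduces the oxocarbenium ion, which leaves PMB on the secondary oxygen.

Step 4
Reactants: 4 (2R)-2-[(4-methoxybenzyl)oxy]but-3-en-1-ol
Product: 5 (2R)-2-[(4-methoxybenzyl)oxy]but-3-enal
Conditions: Dess–Martin periodinane, NaHCO3, CH2Cl2, 0 °C; used at once without chromatography
Reagents that add atoms: none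
Why: Dess–Martin oxidation under buffered, non-basic conditions, chosen to avoid enolisation of the α-alkoxy β,γ-unsaturated aldehyde, which would racemise C8 or move the alkene into conjugation.

Step 5
Reactants: 5 (2R)-2-[(4-methoxybenzyl)oxy]but-3-enal; 6 ethynylmagnesium bromide
Product: 7 (3R,4R)-4-[(4-methoxybenzyl)oxy]hex-5-en-1-yn-3-ol (syn)
Conditions: MgBr2·OEt2, CH2Cl2, −78 °C; then HC≡CMgBr (THF), −78 → −40 °C; aq. NH4Cl
Reagents that add atoms: ethynylmagnesium bromide (6), C#C[Mg]Br
Why: Chelation-controlled (Cram chelate) 1,2-addition: magnesium bridges the aldehyde oxygen and the PMB ether oxygen, and the acetylide attacks the face opposite the vinyl group; this gives the syn (3R,4R) alcohol and so sets C9 from C8.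

Step 6
Reactants: 8 (2Z)-3-methylpent-2-en-4-yn-1-ol
Product: 9 tert-butyldimethyl{[(2Z)-3-methylpent-2-en-4-yn-1-yl]oxy}silane
Conditions: TBSCl, imidazole, CH2Cl2, 0 °C → rt
Reagents that add atoms: tert-butyldimethylsilyl chloride, C[Si](C)(Cl)C(C)(C)C
Why: Standard silylation of a primary allylic alcohol; the Z alkene (future C4=C5) is bought in and not touched.

Step 7
Reactants: 9 tert-butyldimethyl{[(2Z)-3-methylpent-2-en-4-yn-1-yl]oxy}silane
Product: 11 (3Z)-5-[(tert-butyldimethylsilyl)oxy]-3-methylpent-3-enal, via the dienyl(dicyclohexyl)borane 10 (not isolated)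
Conditions: Cy2BH (from BH3·SMe2 and cyclohexene), THF, 0 °C; then H2O2, aq. NaH2PO4/Na2HPO4 buffer (pH 7), 0 °C; used at once
Reagents that add atoms: hydrogen peroxide, OO
Why: Anti-Markovnikov hydration of a terminal alkyne by hydroboration–oxidation: the bulky dialkylborane adds once with boron on the terminal carbon and ignores the trisubstituted alkene; oxidation gives a dienol whose kinetic protonation at the α-carbon (C3) gives the β,γ-unsaturated aldehyde with the Z alkene unchanged. The buffered work-up is meant to keep the alkene out of conjugation.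

Step 8
Reactants: 7 (3R,4R)-4-[(4-methoxybenzyl)oxy]hex-5-en-1-yn-3-ol; 12 methylmagnesium bromide; 11 (3Z)-5-[(tert-butyldimethylsilyl)oxy]-3-methylpent-3-enal
Product: 14 (3R,4R,5Z,9Z)-11-[(tert-butyldimethylsilyl)oxy]-3-[(4-methoxybenzyl)oxy]-5,9-dimethylundeca-1,5,9-triene-4,7-diol as the mixture of both C7 epimers, via the chelated C1 alkenylmagnesium C9 alkoxide 13 (not isolated)
Conditions: MeMgBr (2.4 equiv), CuI (0.15 equiv), Et2O/THF, −10 °C → rt; then 11 (1.6 equiv), −78 → −20 °C; aq. NH4Cl
Reagents that add atoms: methylmagnesium bromide (12), C[Mg]Br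
Why: The first equivalent of 12 turns the C9 hydroxyl into its magnesium alkoxide; a methylcopper species formed from CuI and 12 then adds across the alkyne with methyl on C10 and the metal on C1 in an anti sense, because only that arrangement lets magnesium on C1 close the five-membered O–Mg–C1 chelate 13 with the C9 alkoxide. The closest known reaction type is the copper-catalysed anti-carbomagnesiation of propargylic alcohols with capture of the cyclic alkenylmagnesium by iodine or carbonyl electrophiles. The chelated alkenylmagnesium adds to aldehyde 11 with retention at C1, so the C10–CH3 and C1–C2 bonds form in one flask and C9 and C2 end up cis; the Z geometry of C1=C10 is a consequence of the chelate, not of thermodynamics. No ring of the target is closed; the only ring involved is the transient magnesium chelate. The step needs regioselectivity (methyl on C10) and anti stereochemistry, both secured by the alkoxide, and addition in preference to enolisation of the β,γ-unsaturated aldehyde, which is helped by low temperature and by using 11 in excess so that residual 12 is consumed without loss of 13. The new stereocentre C2 has no reliable controlling element (it is 1,4 to C9 through the chelate), so 14 is expected as a mixture of both C2 epimers, which is carried on as such until steps 12 and 13 erase and reset that centre. C8 and C9 are not touched.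

Step 9
Reactants: 14 the 4,7-diol (mixture of C7 epimers)
Product: 15 (3R,4R,5Z,9Z)-11-[(tert-butyldimethylsilyl)oxy]-4-hydroxy-3-[(4-methoxybenzyl)oxy]-5,9-dimethylundeca-1,5,9-trien-7-yl acetate as the mixture of both C7 epimers
Conditions: AcCl (1.1 equiv), 2,4,6-collidine, CH2Cl2, −78 °C
Reagents that add atoms: acetyl chloride, CC(=O)Cl
Why: Sterically controlled mono-acylation: O2 is flanked by a methylene and an alkene CH, whereas O9 is flanked by the branched C8 and the fully substituted C10, so the acyl chloride should react at O2 only in both epimers. This tells the two allylic hydroxyls apart.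

Step 10
Reactants: 15 the C7 acetate (mixture of C7 epimers)
Product: 16 (3R,4R,5Z,9Z)-4,11-bis[(tert-butyldimethylsilyl)oxy]-3-[(4-methoxybenzyl)oxy]-5,9-dimethylundeca-1,5,9-trien-7-yl acetate as the mixture of both C7 epimers
Conditions: TBSOTf, 2,6-lutidine, CH2Cl2, −78 → 0 °C
Reagents that add atoms: tert-butyldimethylsilyl trifluoromethanesulfonate, C[Si](C)(C(C)(C)C)OS(=O)(=O)C(F)(F)F
Why: A silyl triflate with a hindered base silylates even the crowded O9; the acetate, the PMB ether and the alkenes are inert under these conditions.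

Step 11
Reactants: 16 the silylated acetate (mixture of C7 epimers)
Product: 17 (3R,4R,5Z,9Z)-4,11-bis[(tert-butyldimethylsilyl)oxy]-3-[(4-methoxybenzyl)oxy]-5,9-dimethylundeca-1,5,9-trien-7-ol as the mixture of both C7 epimers
Conditions: K2CO3, MeOH, 0 °C
Reagents that add atoms: none
Why: Base-catalysed methanolysis removes the acetate; silyl ethers and the PMB ether are stable, and the low temperature limits silyl migration from O9 to O2.

Step 12
Reactants: 17 the C7 alcohol (mixture of C7 epimers)
Product: 18 (3R,4R,5Z,9Z)-4,11-bis[(tert-butyldimethylsilyl)oxy]-3-[(4-methoxybenzyl)oxy]-5,9-dimethylundeca-1,5,9-trien-7-one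
Conditions: Dess–Martin periodinane, NaHCO3, CH2Cl2, 0 °C
Reagents that add atoms: none
Why: Dess–Martin oxidation converts both epimeric allylic alcohols into one Z enone and so erases the uncontrolled C2 centre. With O9 silylated the enone cannot close to a hemiketal and aromatise to a furan, and buffered conditions protect the Z geometry and the doubly activated C3 methylene.

Step 13
Reactants: 18 the C2 enone
Product: 19 (3R,4R,5Z,7S,9Z)-4,11-bis[(tert-butyldimethylsilyl)oxy]-3-[(4-methoxybenzyl)oxy]-5,9-dimethylundeca-1,5,9-trien-7-ol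
Conditions: (R)-2-methyl-CBS-oxazaborolidine (0.3 equiv), catecholborane, toluene, −78 °C
Reagents that add atoms: none
Why: Corey–Bakshi–Shibata reduction: the ketone binds the oxazaborolidine boron anti to its larger flank, the Z-trisubstituted alkenyl group, and hydride is delivered within the complex; with the (R)-catalyst and alkenyl as the large group this should give the (S) carbinol at C2, so the single epimer 19 is obtained. Catecholborane at −78 °C should not hydroborate the vinyl group.

Step 14
Reactants: 19 the (7S) alcohol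
Product: 20 (3R,4R,5Z,7S,9Z)-4,7,11-tris[(tert-butyldimethylsilyl)oxy]-3-[(4-methoxybenzyl)oxy]-5,9-dimethylundeca-1,5,9-triene
Conditions: TBSOTf, 2,6-lutidine, CH2Cl2, −78 °C
Reagents that add atoms: tert-butyldimethylsilyl trifluoromethanesulfonate, C[Si](C)(C(C)(C)C)OS(=O)(=O)C(F)(F)F
Why: Routine silylation of an unhindered secondary allylic alcohol; O2 and O9 now carry the same group and can be released together at the end.

Step 15
Reactants: 20 the tris-silyl PMB ether
Product: 21 (3R,4R,5Z,7S,9Z)-4,7,11-tris[(tert-butyldimethylsilyl)oxy]-5,9-dimethylundeca-1,5,9-trien-3-ol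
Conditions: DDQ, CH2Cl2/aq. NaH2PO4/Na2HPO4 buffer (pH 7), 0 °C
Reagents that add atoms: none
Why: Oxidative PMB cleavage: hydride abstraction from the electron-rich benzylic position and hydrolysis of the oxocarbenium ion free O8 alone; silyl ethers and the isolated alkenes are not affected.

Step 16
Reactants: 21 the C8 alcohol; 22 2-(bromomethyl)acrylic acid
Product: 24 (3R,4R,5Z,7S,9Z)-4,7,11-tris[(tert-butyldimethylsilyl)oxy]-5,9-dimethylundeca-1,5,9-trien-3-yl 2-(bromomethyl)prop-2-enoate, via 2-(bromomethyl)acryloyl chloride 23 (not isolated)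
Conditions: 22, (COCl)2, DMF (cat.), CH2Cl2, 0 °C → rt, evaporate; then 21, 2,6-lutidine, CH2Cl2, 0 °C
Reagents that add atoms: 2-(bromomethyl)acrylic acid (22), C=C(CBr)C(=O)O
Why: Acylation of a secondary alcohol by an acid chloride; a hindered, weakly nucleophilic pyridine base is used because nucleophilic amine catalysts would displace the allylic bromide, and the weak base does not provoke silyl migration from O9.

Step 17
Reactants: 24 the 2-(bromomethyl)acrylate
Product: 25 (5R)-3-(bromomethyl)-5-{(1R,2Z,4S,6Z)-1,4,8-tris[(tert-butyldimethylsilyl)oxy]-2,6-dimethylocta-2,6-dien-1-yl}furan-2(5H)-one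
Conditions: second-generation Grubbs catalyst RuCl2(=CHPh)(PCy3)(H2IMes) (10 mol%), toluene, 80 °C
Reagents that add atoms: none
Why: Ring-closing metathesis: the ruthenium carbene loads on the monosubstituted C7 vinyl group and closes onto the acrylate to the five-membered butenolide with loss of ethylene; the two trisubstituted alkenes are hindered and could only give strained rings.

Step 18
Reactants: 25 the bromomethyl butenolide
Product: 26 (5R)-5-{(1R,2Z,4S,6Z)-1,4-bis[(tert-butyldimethylsilyl)oxy]-8-hydroxy-2,6-dimethylocta-2,6-dien-1-yl}-3-(bromomethyl)furan-2(5H)-one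
Conditions: CSA (0.1 equiv), MeOH/CH2Cl2, 0 °C
Reagents that add atoms: none
Why: Acid-catalysed methanolysis removes a primary allylic silyl ether much faster than the two secondary ones; the amine- and fluoride-free medium spares the allylic bromide and the base-sensitive butenolide.

Step 19
Reactants: 26 the C6 allylic alcohol
Product: 27 (2Z,5S,6Z,8R)-8-[(2R)-4-(bromomethyl)-5-oxo-2,5-dihydrofuran-2-yl]-5,8-bis[(tert-butyldimethylsilyl)oxy]-3,7-dimethylocta-2,6-dienal
Conditions: Dess–Martin periodinane, NaHCO3, CH2Cl2, 0 °C; used directly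
Reagents that add atoms: none
Why: Dess–Martin oxidation of the primary allylic alcohol to the Z enal under neutral conditions, chosen to avoid Z to E isomerisation and substitution of the bromide.

Step 20
Reactants: 27 the bromide enal
Product: 29 (3aS,4R,5Z,8S,9Z,11R,11aR)-8,11-bis[(tert-butyldimethylsilyl)oxy]-4-hydroxy-6,10-dimethyl-3-methylidene-3a,4,7,8,11,11a-hexahydrocyclodeca[b]furan-2(3H)-one, via the C13 allylchromium dichloride 28 (not isolated)
Conditions: CrCl2 (8 equiv), THF, rt, slow addition of 27 to high dilution (about 0.003 M)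
Reagents that add atoms: none
Why: Intramolecular chromium-mediated Barbier (Nozaki–Hiyama) allylation: two equivalents of divalent chromium reduce the allylic bromide to a trivalent allylchromium, which adds to the aldehyde through its γ-carbon C7 in a six-membered chair transition state, closing the ten-membered ring at C6–C7 and shifting the alkene to the exocyclic C11=C13 position. Attack on the butenolide face opposite the C9 substituent gives trans H7/H8, and because the ring holds C8 trans to C13 on the allyl unit, the chair with the aldehyde substituent equatorial gives the anti relationship of O6 and C8, that is 6R,7S.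

Step 21
Reactants: 29 the ring alcohol; 30 (2R)-2-methylbutanoic acid
Product: 31 (3aS,4R,5Z,8S,9Z,11R,11aR)-8,11-bis[(tert-butyldimethylsilyl)oxy]-6,10-dimethyl-3-methylidene-2-oxo-2,3,3a,4,7,8,11,11a-octahydrocyclodeca[b]furan-4-yl (2R)-2-methylbutanoate
Conditions: DCC, DMAP (0.2 equiv), CH2Cl2, 0 °C → rt
Reagents that add atoms: (2R)-2-methylbutanoic acid (30), CC[C@@H](C)C(=O)O
Why: Steglich esterification of the only free hydroxyl; the mild, nearly neutral conditions should leave the α-stereocentre of the acid and the methylene lactone intact.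

Step 22
Reactants: 31 the bis-silyl ether
Product: 32 (3aS,4R,5Z,8S,9Z,11R,11aR)-8,11-dihydroxy-6,10-dimethyl-3-methylidene-2-oxo-2,3,3a,4,7,8,11,11a-octahydrocyclodeca[b]furan-4-yl (2R)-2-methylbutanoate (CNP0176600.1)
Conditions: HF·pyridine, pyridine, THF, 0 °C → rt
Reagents that add atoms: none
Why: Fluoride cleavage of the two secondary allylic silyl ethers under buffered, weakly acidic conditions; basic fluoride is avoided because it would invite acyl migration, translactonisation and conjugate addition to the methylene lactone.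

## Compound list

1 | racemic butadiene monoxide (2-vinyloxirane) | C=CC1CO1 | starting material
2 | (2R)-but-3-ene-1,2-diol | C=C[C@@H](O)CO | intermediate
3 | (4R)-4-ethenyl-2-(4-methoxyphenyl)-1,3-dioxolane (acetal carbon as both epimers) | C=C[C@@H]1COC(c2ccc(OC)cc2)O1 | intermediate
4 | (2R)-2-[(4-methoxybenzyl)oxy]but-3-en-1-ol | C=C[C@@H](OCc1ccc(OC)cc1)CO | intermediate
5 | (2R)-2-[(4-methoxybenzyl)oxy]but-3-enal | C=C[C@@H](OCc1ccc(OC)cc1)C=O | intermediate
6 | ethynylmagnesium bromide | C#C[Mg]Br | starting material
7 | (3R,4R)-4-[(4-methoxybenzyl)oxy]hex-5-en-1-yn-3-ol | C#C[C@@H](O)[C@H](OCc1ccc(OC)cc1)C=C | intermediate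
8 | (2Z)-3-methylpent-2-en-4-yn-1-ol | C#C/C(C)=C\CO | starting material
9 | tert-butyldimethyl{[(2Z)-3-methylpent-2-en-4-yn-1-yl]oxy}silane | C#C/C(C)=C\CO[Si](C)(C)C(C)(C)C | intermediate
10 | dicyclohexyl{(1E,3Z)-5-[(tert-butyldimethylsilyl)oxy]-3-methylpenta-1,3-dien-1-yl}borane (not isolated) | C1CCCCC1B(C2CCCCC2)/C=C/C(C)=C\CO[Si](C)(C)C(C)(C)C | intermediate
11 | (3Z)-5-[(tert-butyldimethylsilyl)oxy]-3-methylpent-3-enal | O=CC/C(C)=C\CO[Si](C)(C)C(C)(C)C | intermediate
12 | methylmagnesium bromide | C[Mg]Br | starting material
13 | (5R)-5-{(1R)-1-[(4-methoxybenzyl)oxy]prop-2-en-1-yl}-4-methyl-2,5-dihydro-1,2-oxamagnesole (chelated C1 alkenylmagnesium C9 alkoxide; not isolated) | C=C[C@@H](OCc1ccc(OC)cc1)[C@@H]2O[Mg]C=C2C | intermediate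
14 | (3R,4R,5Z,9Z)-11-[(tert-butyldimethylsilyl)oxy]-3-[(4-methoxybenzyl)oxy]-5,9-dimethylundeca-1,5,9-triene-4,7-diol (mixture of both C7 epimers) | C=C[C@@H](OCc1ccc(OC)cc1)[C@H](O)/C(C)=C\C(O)C/C(C)=C\CO[Si](C)(C)C(C)(C)C | intermediate
15 | (3R,4R,5Z,9Z)-11-[(tert-butyldimethylsilyl)oxy]-4-hydroxy-3-[(4-methoxybenzyl)oxy]-5,9-dimethylundeca-1,5,9-trien-7-yl acetate (mixture of both C7 epimers) | C=C[C@@H](OCc1ccc(OC)cc1)[C@H](O)/C(C)=C\C(OC(C)=O)C/C(C)=C\CO[Si](C)(C)C(C)(C)C | intermediate
16 | (3R,4R,5Z,9Z)-4,11-bis[(tert-butyldimethylsilyl)oxy]-3-[(4-methoxybenzyl)oxy]-5,9-dimethylundeca-1,5,9-trien-7-yl acetate (mixture of both C7 epimers) | C=C[C@@H](OCc1ccc(OC)cc1)[C@H](O[Si](C)(C)C(C)(C)C)/C(C)=C\C(OC(C)=O)C/C(C)=C\CO[Si](C)(C)C(C)(C)C | intermediate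
17 | (3R,4R,5Z,9Z)-4,11-bis[(tert-butyldimethylsilyl)oxy]-3-[(4-methoxybenzyl)oxy]-5,9-dimethylundeca-1,5,9-trien-7-ol (mixture of both C7 epimers) | C=C[C@@H](OCc1ccc(OC)cc1)[C@H](O[Si](C)(C)C(C)(C)C)/C(C)=C\C(O)C/C(C)=C\CO[Si](C)(C)C(C)(C)C | intermediate
18 | (3R,4R,5Z,9Z)-4,11-bis[(tert-butyldimethylsilyl)oxy]-3-[(4-methoxybenzyl)oxy]-5,9-dimethylundeca-1,5,9-trien-7-one | C=C[C@@H](OCc1ccc(OC)cc1)[C@H](O[Si](C)(C)C(C)(C)C)/C(C)=C\C(=O)C/C(C)=C\CO[Si](C)(C)C(C)(C)C | intermediate
19 | (3R,4R,5Z,7S,9Z)-4,11-bis[(tert-butyldimethylsilyl)oxy]-3-[(4-methoxybenzyl)oxy]-5,9-dimethylundeca-1,5,9-trien-7-ol | C=C[C@@H](OCc1ccc(OC)cc1)[C@H](O[Si](C)(C)C(C)(C)C)/C(C)=C\[C@@H](O)C/C(C)=C\CO[Si](C)(C)C(C)(C)C | intermediate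
20 | (3R,4R,5Z,7S,9Z)-4,7,11-tris[(tert-butyldimethylsilyl)oxy]-3-[(4-methoxybenzyl)oxy]-5,9-dimethylundeca-1,5,9-triene | C=C[C@@H](OCc1ccc(OC)cc1)[C@H](O[Si](C)(C)C(C)(C)C)/C(C)=C\[C@@H](O[Si](C)(C)C(C)(C)C)C/C(C)=C\CO[Si](C)(C)C(C)(C)C | intermediate
21 | (3R,4R,5Z,7S,9Z)-4,7,11-tris[(tert-butyldimethylsilyl)oxy]-5,9-dimethylundeca-1,5,9-trien-3-ol | C=C[C@@H](O)[C@H](O[Si](C)(C)C(C)(C)C)/C(C)=C\[C@@H](O[Si](C)(C)C(C)(C)C)C/C(C)=C\CO[Si](C)(C)C(C)(C)C | intermediate
22 | 2-(bromomethyl)acrylic acid | C=C(CBr)C(=O)O | starting material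
23 | 2-(bromomethyl)acryloyl chloride (not isolated) | C=C(CBr)C(=O)Cl | intermediate
24 | (3R,4R,5Z,7S,9Z)-4,7,11-tris[(tert-butyldimethylsilyl)oxy]-5,9-dimethylundeca-1,5,9-trien-3-yl 2-(bromomethyl)prop-2-enoate | C=C[C@@H](OC(=O)C(=C)CBr)[C@H](O[Si](C)(C)C(C)(C)C)/C(C)=C\[C@@H](O[Si](C)(C)C(C)(C)C)C/C(C)=C\CO[Si](C)(C)C(C)(C)C | intermediate
25 | (5R)-3-(bromomethyl)-5-{(1R,2Z,4S,6Z)-1,4,8-tris[(tert-butyldimethylsilyl)oxy]-2,6-dimethylocta-2,6-dien-1-yl}furan-2(5H)-one | BrCC1=C[C@@H](OC1=O)[C@H](O[Si](C)(C)C(C)(C)C)/C(C)=C\[C@@H](O[Si](C)(C)C(C)(C)C)C/C(C)=C\CO[Si](C)(C)C(C)(C)C | intermediate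
26 | (5R)-5-{(1R,2Z,4S,6Z)-1,4-bis[(tert-butyldimethylsilyl)oxy]-8-hydroxy-2,6-dimethylocta-2,6-dien-1-yl}-3-(bromomethyl)furan-2(5H)-one | BrCC1=C[C@@H](OC1=O)[C@H](O[Si](C)(C)C(C)(C)C)/C(C)=C\[C@@H](O[Si](C)(C)C(C)(C)C)C/C(C)=C\CO | intermediate
27 | (2Z,5S,6Z,8R)-8-[(2R)-4-(bromomethyl)-5-oxo-2,5-dihydrofuran-2-yl]-5,8-bis[(tert-butyldimethylsilyl)oxy]-3,7-dimethylocta-2,6-dienal | BrCC1=C[C@@H](OC1=O)[C@H](O[Si](C)(C)C(C)(C)C)/C(C)=C\[C@@H](O[Si](C)(C)C(C)(C)C)C/C(C)=C\C=O | intermediate
28 | C13 allylchromium dichloride derived from 27 (trivalent chromium; not isolated) | Cl[Cr](Cl)CC1=C[C@@H](OC1=O)[C@H](O[Si](C)(C)C(C)(C)C)/C(C)=C\[C@@H](O[Si](C)(C)C(C)(C)C)C/C(C)=C\C=O | intermediate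
29 | (3aS,4R,5Z,8S,9Z,11R,11aR)-8,11-bis[(tert-butyldimethylsilyl)oxy]-4-hydroxy-6,10-dimethyl-3-methylidene-3a,4,7,8,11,11a-hexahydrocyclodeca[b]furan-2(3H)-one | C=C1C(=O)O[C@@H]2[C@@H]1[C@H](O)/C=C(/C)C[C@H](O[Si](C)(C)C(C)(C)C)/C=C(/C)[C@H]2O[Si](C)(C)C(C)(C)C | intermediate
30 | (2R)-2-methylbutanoic acid | CC[C@@H](C)C(=O)O | starting material
31 | (3aS,4R,5Z,8S,9Z,11R,11aR)-8,11-bis[(tert-butyldimethylsilyl)oxy]-6,10-dimethyl-3-methylidene-2-oxo-2,3,3a,4,7,8,11,11a-octahydrocyclodeca[b]furan-4-yl (2R)-2-methylbutanoate | C=C1C(=O)O[C@@H]2[C@@H]1[C@H](OC(=O)[C@H](C)CC)/C=C(/C)C[C@H](O[Si](C)(C)C(C)(C)C)/C=C(/C)[C@H]2O[Si](C)(C)C(C)(C)C | intermediate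
32 | (3aS,4R,5Z,8S,9Z,11R,11aR)-8,11-dihydroxy-6,10-dimethyl-3-methylidene-2-oxo-2,3,3a,4,7,8,11,11a-octahydrocyclodeca[b]furan-4-yl (2R)-2-methylbutanoate (CNP0176600.1) | C=C1C(=O)O[C@@H]2[C@@H]1[C@H](OC(=O)[C@H](C)CC)/C=C(/C)C[C@H](O)/C=C(/C)[C@H]2O | target

## Step count and least certain steps

Total step count: 22. Longest linear sequence: 20 steps (from 1 through steps 1–5 and 8–22). The second fragment takes 2 steps (6 and 7) from 8.

**Step 8 (key step).** The most likely failures are proton transfer from the doubly activated C3 methylene of 11 to the basic organomagnesium species instead of addition, consumption of 11 by 12 left over from the carbometallation, and incomplete methyl transfer because the terminal alkyne is partly deprotonated. The lack of control at C2 is already absorbed by steps 12 and 13. Fallback: the union is split into two stages with a non-basic C1–C2 coupling. Starting from 7, the same copper-catalysed methylmagnesiation is quenched with iodine instead of the aldehyde, which should give (1Z,3R,4R)-1-iodo-4-[(4-methoxybenzyl)oxy]-2-methylhexa-1,5-dien-3-ol F1. Silylation with TBSOTf and 2,6-lutidine gives its C9 silyl ether, tert-butyl{[(1Z,3R,4R)-1-iodo-4-[(4-methoxybenzyl)oxy]-2-methylhexa-1,5-dien-3-yl]oxy}dimethylsilane F2. A Nozaki–Hiyama–Kishi coupling of F2 with 11 (CrCl2, catalytic NiCl2, DMF) then gives 17 directly, where the route is rejoined before step 12.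

**Step 20.** Closure of a strained ten-membered ring competes with intermolecular coupling and simple reduction of the bromide. If the ring closes, the aldehyde may react through the alternative chair with its substituent axial, that is with the wrong facial selectivity at C6. Fallback for the second case: starting from 27, the cyclisation product of opposite C6 configuration, (3aS,4S,5Z,8S,9Z,11R,11aR)-8,11-bis[(tert-butyldimethylsilyl)oxy]-4-hydroxy-6,10-dimethyl-3-methylidene-3a,4,7,8,11,11a-hexahydrocyclodeca[b]furan-2(3H)-one F3, is esterified with 30 under Mitsunobu conditions (PPh3, diisopropyl azodicarboxylate). This inverts C6 and installs the ester in one operation, coming back to the route at 31.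

**Step 17.** The allylic bromide may be displaced or may decompose the ruthenium carbene, and cyclisation onto the electron-poor 1,1-disubstituted alkene may be slow enough for dimerisation at the vinyl group to take over. Fallback: C13 is carried as a PMB ether through esterification and metathesis. Starting from 22, sodium 4-methoxybenzyl oxide (4-methoxybenzyl alcohol, NaH, THF) gives 2-{[(4-methoxybenzyl)oxy]methyl}acrylic acid F4. Esterification of 21 with F4 (DCC, DMAP) gives (3R,4R,5Z,7S,9Z)-4,7,11-tris[(tert-butyldimethylsilyl)oxy]-5,9-dimethylundeca-1,5,9-trien-3-yl 2-{[(4-methoxybenzyl)oxy]methyl}prop-2-enoate F5. Ring-closing metathesis with the same ruthenium catalyst gives the 3-{[(4-methoxybenzyl)oxy]methyl} analogue of 25 F6, DDQ gives the 3-(hydroxymethyl) analogue of 25 F7, and CBr4 with PPh3 (Appel reaction) converts F7 into 25, where the route is rejoined.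

**Step 13.** Facial selectivity may be poor if the twisted Z-alkenyl group is not recognised as the larger ketone flank, or if the existing C8/C9 centres oppose the catalyst. Fallback: starting from 18, a Luche reduction (NaBH4, CeCl3·7H2O, MeOH) gives the epimer mixture 17, from which 19 and the (7R) epimer of 19 F8 are separated. F8 is then inverted by a Mitsunobu reaction with 4-nitrobenzoic acid to (3R,4R,5Z,7S,9Z)-4,11-bis[(tert-butyldimethylsilyl)oxy]-3-[(4-methoxybenzyl)oxy]-5,9-dimethylundeca-1,5,9-trien-7-yl 4-nitrobenzoate F9, and methanolysis (K2CO3, MeOH) returns to the route at 19.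

**Step 7.** During oxidative work-up of the dienylborane the C4=C5 alkene may migrate into conjugation with the new aldehyde, with loss of the Z geometry, and double hydroboration of the alkyne is possible. Fallback: the aldehyde is made by alcohol oxidation instead. Starting from 9, semi-hydrogenation (H2, Pd/CaCO3 poisoned with Pb(OAc)2, quinoline) gives tert-butyldimethyl{[(2Z)-3-methylpenta-2,4-dien-1-yl]oxy}silane F10. Hydroboration of the terminal vinyl group with 9-BBN and oxidation (H2O2, NaOH) gives (3Z)-5-[(tert-butyldimethylsilyl)oxy]-3-methylpent-3-en-1-ol F11, and buffered Dess–Martin oxidation of F11 comes back to the route at 11.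

**Step 5.** THF from the Grignard solution may compete with the PMB oxygen for magnesium, eroding chelation control in favour of the anti adduct. Fallback: starting from 5, the anti adduct (3S,4R)-4-[(4-methoxybenzyl)oxy]hex-5-en-1-yn-3-ol F12 formed alongside 7 is separated. It is inverted at C9 by a Mitsunobu reaction with 4-nitrobenzoic acid to (3R,4R)-4-[(4-methoxybenzyl)oxy]hex-5-en-1-yn-3-yl 4-nitrobenzoate F13, and methanolysis (K2CO3, MeOH) comes back to the route at 7.

## Further compounds

F1 | step 8 | (1Z,3R,4R)-1-iodo-4-[(4-methoxybenzyl)oxy]-2-methylhexa-1,5-dien-3-ol | C=C[C@@H](OCc1ccc(OC)cc1)[C@H](O)/C(C)=C\I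
F2 | step 8 | tert-butyl{[(1Z,3R,4R)-1-iodo-4-[(4-methoxybenzyl)oxy]-2-methylhexa-1,5-dien-3-yl]oxy}dimethylsilane | C=C[C@@H](OCc1ccc(OC)cc1)[C@H](O[Si](C)(C)C(C)(C)C)/C(C)=C\I
F3 | step 20 | (3aS,4S,5Z,8S,9Z,11R,11aR)-8,11-bis[(tert-butyldimethylsilyl)oxy]-4-hydroxy-6,10-dimethyl-3-methylidene-3a,4,7,8,11,11a-hexahydrocyclodeca[b]furan-2(3H)-one (C6 epimer of 29) | C=C1C(=O)O[C@@H]2[C@@H]1[C@@H](O)/C=C(/C)C[C@H](O[Si](C)(C)C(C)(C)C)/C=C(/C)[C@H]2O[Si](C)(C)C(C)(C)C
F4 | step 17 | 2-{[(4-methoxybenzyl)oxy]methyl}acrylic acid | C=C(COCc1ccc(OC)cc1)C(=O)O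
F5 | step 17 | (3R,4R,5Z,7S,9Z)-4,7,11-tris[(tert-butyldimethylsilyl)oxy]-5,9-dimethylundeca-1,5,9-trien-3-yl 2-{[(4-methoxybenzyl)oxy]methyl}prop-2-enoate | C=C[C@@H](OC(=O)C(=C)COCc1ccc(OC)cc1)[C@H](O[Si](C)(C)C(C)(C)C)/C(C)=C\[C@@H](O[Si](C)(C)C(C)(C)C)C/C(C)=C\CO[Si](C)(C)C(C)(C)C
F6 | step 17 | (5R)-3-{[(4-methoxybenzyl)oxy]methyl}-5-{(1R,2Z,4S,6Z)-1,4,8-tris[(tert-butyldimethylsilyl)oxy]-2,6-dimethylocta-2,6-dien-1-yl}furan-2(5H)-one | COc1ccc(COCC2=C[C@@H](OC2=O)[C@H](O[Si](C)(C)C(C)(C)C)/C(C)=C\[C@@H](O[Si](C)(C)C(C)(C)C)C/C(C)=C\CO[Si](C)(C)C(C)(C)C)cc1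
F7 | step 17 | (5R)-3-(hydroxymethyl)-5-{(1R,2Z,4S,6Z)-1,4,8-tris[(tert-butyldimethylsilyl)oxy]-2,6-dimethylocta-2,6-dien-1-yl}furan-2(5H)-one | OCC1=C[C@@H](OC1=O)[C@H](O[Si](C)(C)C(C)(C)C)/C(C)=C\[C@@H](O[Si](C)(C)C(C)(C)C)C/C(C)=C\CO[Si](C)(C)C(C)(C)C
F8 | step 13 | (3R,4R,5Z,7R,9Z)-4,11-bis[(tert-butyldimethylsilyl)oxy]-3-[(4-methoxybenzyl)oxy]-5,9-dimethylundeca-1,5,9-trien-7-ol (C7 epimer of 19) | C=C[C@@H](OCc1ccc(OC)cc1)[C@H](O[Si](C)(C)C(C)(C)C)/C(C)=C\[C@H](O)C/C(C)=C\CO[Si](C)(C)C(C)(C)C
F9 | step 13 | (3R,4R,5Z,7S,9Z)-4,11-bis[(tert-butyldimethylsilyl)oxy]-3-[(4-methoxybenzyl)oxy]-5,9-dimethylundeca-1,5,9-trien-7-yl 4-nitrobenzoate | C=C[C@@H](OCc1ccc(OC)cc1)[C@H](O[Si](C)(C)C(C)(C)C)/C(C)=C\[C@@H](OC(=O)c1ccc(cc1)[N+](=O)[O-])C/C(C)=C\CO[Si](C)(C)C(C)(C)C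
F10 | step 7 | tert-butyldimethyl{[(2Z)-3-methylpenta-2,4-dien-1-yl]oxy}silane | C=C/C(C)=C\CO[Si](C)(C)C(C)(C)C
F11 | step 7 | (3Z)-5-[(tert-butyldimethylsilyl)oxy]-3-methylpent-3-en-1-ol | OCC/C(C)=C\CO[Si](C)(C)C(C)(C)C
F12 | step 5 | (3S,4R)-4-[(4-methoxybenzyl)oxy]hex-5-en-1-yn-3-ol | C#C[C@H](O)[C@H](OCc1ccc(OC)cc1)C=C
F13 | step 5 | (3R,4R)-4-[(4-methoxybenzyl)oxy]hex-5-en-1-yn-3-yl 4-nitrobenzoate | C#C[C@@H](OC(=O)c1ccc(cc1)[N+](=O)[O-])[C@H](OCc1ccc(OC)cc1)C=C
A1 | alternative 1 | ten-membered C6 carbinol with C11 acrolein acetal, O2/O8/O9 as TBS ethers | C=C(C2OCCO2)[C@@H]1[C@@H](O[Si](C)(C)C(C)(C)C)[C@H](O[Si](C)(C)C(C)(C)C)/C(C)=C\[C@@H](O[Si](C)(C)C(C)(C)C)C/C(C)=C\[C@H]1O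
A2 | alternative 1 | thirteen-membered C6–O–C13 bis-allylic ether (C13 and C8 trans on C7=C11) | O1C/C(C2OCCO2)=C/[C@@H](O[Si](C)(C)C(C)(C)C)[C@H](O[Si](C)(C)C(C)(C)C)/C(C)=C\[C@@H](O[Si](C)(C)C(C)(C)C)C/C(C)=C\C1
A3 | alternative 1 | lithium diisopropylamide, LiN(iPr)2 | [Li+].CC(C)[N-]C(C)C
A4 | alternative 2 | C2 TBS ether of 32 | C=C1C(=O)O[C@@H]2[C@@H]1[C@H](OC(=O)[C@H](C)CC)/C=C(/C)C[C@H](O[Si](C)(C)C(C)(C)C)/C=C(/C)[C@H]2O
A5 | alternative 2 | seco C9 aldehyde with (Z)-C10 alkenyl iodide | C=C1C(=O)O[C@@H](C=O)[C@@H]1[C@H](OC(=O)[C@H](C)CC)/C=C(/C)C[C@H](O[Si](C)(C)C(C)(C)C)/C=C(/C)I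
A6 | alternative 2 | chromium dichloride, CrCl2 | [Cr+2].[Cl-].[Cl-]
A7 | alternative 2 | nickel dichloride, NiCl2 | [Ni+2].[Cl-].[Cl-]
A8 | alternative 3 | protected (1(10)Z,4Z)-cyclodeca-1(10),4-dien-9-one | C=C(COCc1ccc(OC)cc1)[C@@H]2[C@@H](OCc1ccc(OC)cc1)C(=O)/C(C)=C\[C@@H](O[Si](C)(C)C(C)(C)C)C/C(C)=C\[C@H]2O[Si](CC)(CC)CC
A9 | alternative 3 | cis-decalin with tertiary C9 hydroxyl and equatorial C5 mesylate | C=C(COCc1ccc(OC)cc1)[C@@H]2[C@@H](OCc1ccc(OC)cc1)[C@]3(O)C(C)=C[C@@H](O[Si](C)(C)C(C)(C)C)C[C@]3(C)[C@H](OS(C)(=O)=O)[C@H]2O[Si](CC)(CC)CC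
A10 | alternative 3 | potassium tert-butoxide, KOtBu | [K+].CC(C)(C)[O-]
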